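## Retrosynthetic overview

1. Numbering: ring carbons C1 (CHOAc), C2, C3, C4(Me)=C5, C6=C7(iPr), C8, C9, C10(Me)(OH), C11(H), C12, C13, C14(Me), with the ether oxygen between C11 and C14. The strategy rests on C7, the fully substituted diene carbon beside the C8 methylene of the 14-membered ring: its geometry is set outside the ring as a (Z)-enol triflate, and the carbocycle is closed at C7–C8 by B-alkyl Suzuki coupling of the C8=C9 vinyl group on C10.
2. Seco triflate 21 comes from C2–C3 alkylation of the methyl-ketone enolate of tetrahydrofuran 17 with dienyl bromide 8, followed by reagent-controlled reduction at C1.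
3. Bromide 8 comes from methyl isobutyrylacetate (C5–C7 and iPr, chelation-controlled triflation) and a stabilised ylide (C3, C4, Me; E-selective Wittig).
4. Ketone 17 comes from (R)-linalool (C14 from the chiral pool): allylic hydroxylation, asymmetric epoxidation with 5-exo epoxide opening (C10, C11, tetrahydrofuran), vinyl to acetyl at C14, hydroxymethyl to vinyl at C10.
5. Ring order: tetrahydrofuran first (step 7), carbocycle last (step 16); then desilylation and acetylation of the C1 hydroxyl.

Key step: step 16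

Remark: commercial (R)-(−)-linalool of high enantiomeric purity is assumed; residual (S)-enantiomer would appear after step 7 as the trans-tetrahydrofuran diastereomer and is removed there.
Remark: the C10 hydroxyl is carried through the ring closure as a triethylsilyl ether (a spectator change), which prevents hemiketal formation with the C1 ketone and consumption of 9-BBN.

## Route

Step 1
Reactants: 1 methyl 4-methyl-3-oxopentanoate
Product: 2 methyl (2Z)-4-methyl-3-(trifluoromethanesulfonyloxy)pent-2-enoate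
Conditions: Tf2O, aq. LiOH, toluene, 0–5 °C
Reagents that add atoms: trifluoromethanesulfonic anhydride, O=S(=O)(OS(=O)(=O)C(F)(F)F)C(F)(F)F
Why: O-sulfonylation of the lithium-chelated (Z)-enolate of the β-keto ester (chelation-controlled enol triflate formation) should place the triflate oxygen cis to the ester carbon, the future C5.

Step 2
Reactants: 2 methyl (2Z)-4-methyl-3-(trifluoromethanesulfonyloxy)pent-2-enoate
Product: 3 (2Z)-1-hydroxy-4-methylpent-2-en-3-yl trifluoromethanesulfonate
Conditions: iBu2AlH, CH2Cl2, −78 °C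
Reagents that add atoms: none
Why: 1,2-reduction of the conjugated ester by the aluminium hydride should give the allylic alcohol, the enol triflate being inert to hydride at low temperature so that the olefin geometry is kept.

Step 3
Reactants: 3 (2Z)-1-hydroxy-4-methylpent-2-en-3-yl trifluoromethanesulfonate; 4 ethyl 2-(triphenylphosphoranylidene)propanoate
Product: 6 ethyl (2E,4Z)-2,6-dimethyl-5-(trifluoromethanesulfonyloxy)hepta-2,4-dienoate, via enal 5 (not isolated)
Conditions: MnO2, ylide 4, CH2Cl2, rt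
Reagents that add atoms: none
Why: MnO2 oxidises the allylic alcohol to the sensitive β-triflyloxy enal, which the stabilised ylide should trap at once in an E-selective Wittig reaction (tandem oxidation–Wittig) to form the trisubstituted C4=C5 bond.

Step 4
Reactants: 6 ethyl (2E,4Z)-2,6-dimethyl-5-(trifluoromethanesulfonyloxy)hepta-2,4-dienoate
Product: 7 (3Z,5E)-7-hydroxy-2,6-dimethylhepta-3,5-dien-3-yl trifluoromethanesulfonate
Conditions: iBu2AlH, CH2Cl2, −78 °C
Reagents that add atoms: none
Why: 1,2-reduction of the dienoate should give the primary allylic alcohol at C3 without touching the dienyl triflate.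

Step 5
Reactants: 7 (3Z,5E)-7-hydroxy-2,6-dimethylhepta-3,5-dien-3-yl trifluoromethanesulfonate
Product: 8 (3Z,5E)-7-bromo-2,6-dimethylhepta-3,5-dien-3-yl trifluoromethanesulfonate
Conditions: CBr4, PPh3, CH2Cl2, 0 °C
Reagents that add atoms: carbon tetrabromide, BrC(Br)(Br)Br
Why: the Appel reaction converts the primary allylic alcohol by SN2 displacement under neutral conditions, which should preserve both olefin geometries and the triflate (the bromide is used without storage).

Step 6
Reactants: 9 (R)-(−)-linalool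
Product: 10 (2E,6R)-2,6-dimethylocta-2,7-diene-1,6-diol
Conditions: SeO2 (cat.), t-BuOOH, salicylic acid (cat.), CH2Cl2, rt
Reagents that add atoms: tert-butyl hydroperoxide, CC(C)(C)OO; selenium dioxide, O=[Se]=O
Why: catalytic SeO2 allylic oxidation (ene reaction followed by a [2,3]-sigmatropic shift) should hydroxylate only the (E)-methyl group of the trisubstituted olefin, the vinyl carbinol having no allylic hydrogen.

Step 7
Reactants: 10 (2E,6R)-2,6-dimethylocta-2,7-diene-1,6-diol
Product: 12 (2R)-2-[(2S,5R)-5-ethenyl-5-methyloxolan-2-yl]propane-1,2-diol, via epoxy diol 11 (not isolated)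
Conditions: Ti(OiPr)4 (cat.), D-(−)-diethyl tartrate, t-BuOOH, 4 Å MS, CH2Cl2, −20 °C; then CSA (cat.), CH2Cl2, 0 °C to rt (crude epoxide)
Reagents that add atoms: tert-butyl hydroperoxide, CC(C)(C)OO
Why: Sharpless asymmetric epoxidation of the (E)-2-methylallylic alcohol with the (S,S)-tartrate should give the (2R,3R)-epoxide 11 (setting C10), and acid then promotes 5-exo opening by the C14 tertiary hydroxyl at C11 with inversion, which sets C11 (S) and closes the 2,5-cis-tetrahydrofuran, attack at C10 (6-endo) being disfavoured by the adjacent hydroxymethyl group.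

Step 8
Reactants: 12 (2R)-2-[(2S,5R)-5-ethenyl-5-methyloxolan-2-yl]propane-1,2-diol
Product: 13 (2R)-2-[(2S,5R)-5-ethenyl-5-methyloxolan-2-yl]propane-1,2-diol bis(triethylsilyl) ether
Conditions: Et3SiOTf, 2,6-lutidine, CH2Cl2, −78 °C to 0 °C
Reagents that add atoms: triethylsilyl trifluoromethanesulfonate, CC[Si](CC)(CC)OS(=O)(=O)C(F)(F)F
Why: the silyl triflate is reactive enough to silylate the tertiary as well as the primary hydroxyl, which differentiates them for later (primary ether oxidisable, tertiary ether persistent).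

Step 9
Reactants: 13 (2R)-2-[(2S,5R)-5-ethenyl-5-methyloxolan-2-yl]propane-1,2-diol bis(triethylsilyl) ether
Product: 14 1-[(2R,5S)-5-[(2R)-1,2-bis(triethylsilyloxy)propan-2-yl]-2-methyloxolan-2-yl]ethan-1-ol (both epimers at the carbinol carbon)
Conditions: Co(acac)2 (cat.), PhSiH3, O2 (1 atm), THF, rt
Reagents that add atoms: dioxygen, O=O
Why: Mukaiyama hydration (hydrogen-atom transfer from a cobalt hydride to the terminal carbon, trapping of the secondary C1 radical by O2 and reduction) should give the Markovnikov alcohol regardless of the neighbouring quaternary centre, the epimer mixture being of no consequence.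

Step 10
Reactants: 14 1-[(2R,5S)-5-[(2R)-1,2-bis(triethylsilyloxy)propan-2-yl]-2-methyloxolan-2-yl]ethan-1-ol
Product: 15 1-[(2R,5S)-5-[(2R)-1,2-bis(triethylsilyloxy)propan-2-yl]-2-methyloxolan-2-yl]ethan-1-one
Conditions: Dess–Martin periodinane, pyridine, CH2Cl2, 0 °C to rt
Reagents that add atoms: none
Why: buffered Dess–Martin oxidation of the secondary alcohol should give the methyl ketone (C1, C2) without loss of the silyl ethers.

Step 11
Reactants: 15 1-[(2R,5S)-5-[(2R)-1,2-bis(triethylsilyloxy)propan-2-yl]-2-methyloxolan-2-yl]ethan-1-one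
Product: 16 (2S)-2-[(2S,5R)-5-acetyl-5-methyloxolan-2-yl]-2-(triethylsilyloxy)propanal
Conditions: (COCl)2, DMSO, CH2Cl2, −78 °C to −40 °C; then Et3N, −78 °C to rt
Reagents that add atoms: none
Why: under Swern conditions a primary triethylsilyl ether is oxidised directly (the chlorodimethylsulfonium salt cleaves the unhindered O–Si bond and the alkoxysulfonium ion collapses to the aldehyde on addition of Et3N), while the tertiary silyl ether and the ketone should stay untouched.

Step 12
Reactants: 16 (2S)-2-[(2S,5R)-5-acetyl-5-methyloxolan-2-yl]-2-(triethylsilyloxy)propanal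
Product: 17 1-[(2R,5S)-2-methyl-5-[(2R)-2-(triethylsilyloxy)but-3-en-2-yl]oxolan-2-yl]ethan-1-one
Conditions: Ph3PCH3Br, KN(SiMe3)2, THF, 0 °C; then 16, −78 °C to 0 °C
Reagents that add atoms: methyltriphenylphosphonium bromide (as its ylide), C[P+](c1ccccc1)(c1ccccc1)c1ccccc1.[Br-]
Why: in this Wittig methylenation about one equivalent of ylide at low temperature should react with the aldehyde much faster than with the methyl ketone flanked by quaternary C14, and the fully substituted C10 cannot epimerise.

Step 13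
Reactants: 17 1-[(2R,5S)-2-methyl-5-[(2R)-2-(triethylsilyloxy)but-3-en-2-yl]oxolan-2-yl]ethan-1-one; 8 (3Z,5E)-7-bromo-2,6-dimethylhepta-3,5-dien-3-yl trifluoromethanesulfonate
Product: 19 (3Z,5E)-2,6-dimethyl-9-[(2R,5S)-2-methyl-5-[(2R)-2-(triethylsilyloxy)but-3-en-2-yl]oxolan-2-yl]-9-oxonona-3,5-dien-3-yl trifluoromethanesulfonate, via lithium enolate 18 (not isolated)
Conditions: LiN(iPr)2, THF, −78 °C; then 8, DMPU, −78 °C to −30 °C
Reagents that add atoms: none
Why: deprotonation can occur only at the methyl group (C14 is quaternary), and SN2 alkylation of the lithium enolate by the primary allylic bromide should form the C2–C3 bond with both diene geometries intact.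

Step 14
Reactants: 19 (3Z,5E)-2,6-dimethyl-9-[(2R,5S)-2-methyl-5-[(2R)-2-(triethylsilyloxy)but-3-en-2-yl]oxolan-2-yl]-9-oxonona-3,5-dien-3-yl trifluoromethanesulfonate
Product: 20 (3Z,5E,9S)-9-hydroxy-2,6-dimethyl-9-[(2R,5S)-2-methyl-5-[(2R)-2-(triethylsilyloxy)but-3-en-2-yl]oxolan-2-yl]nona-3,5-dien-3-yl trifluoromethanesulfonate
Conditions: (R)-2-methyl-CBS-oxazaborolidine (cat.), catecholborane, toluene, −78 °C to −40 °C
Reagents that add atoms: none
Why: in this Corey–Bakshi–Shibata reduction the ketone should bind the catalyst boron with the bulky quaternary C14 substituent turned away, so that hydride is delivered to the Re face of C1 and sets the (1S) carbinol under reagent control, while catecholborane leaves the alkenes untouched at this temperature.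

Step 15
Reactants: 20 (3Z,5E,9S)-9-hydroxy-2,6-dimethyl-9-[(2R,5S)-2-methyl-5-[(2R)-2-(triethylsilyloxy)but-3-en-2-yl]oxolan-2-yl]nona-3,5-dien-3-yl trifluoromethanesulfonate
Product: 21 (3Z,5E,9S)-9-[(tert-butyldimethylsilyl)oxy]-2,6-dimethyl-9-[(2R,5S)-2-methyl-5-[(2R)-2-(triethylsilyloxy)but-3-en-2-yl]oxolan-2-yl]nona-3,5-dien-3-yl trifluoromethanesulfonate
Conditions: t-BuMe2SiOTf, 2,6-lutidine, CH2Cl2, −78 °C to 0 °C
Reagents that add atoms: tert-butyldimethylsilyl trifluoromethanesulfonate, CC(C)(C)[Si](C)(C)OS(=O)(=O)C(F)(F)F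
Why: the silyl triflate should silylate the hindered secondary C1 hydroxyl, the only free hydroxyl, to give the seco precursor.

Step 16
Reactants: 21 (3Z,5E,9S)-9-[(tert-butyldimethylsilyl)oxy]-2,6-dimethyl-9-[(2R,5S)-2-methyl-5-[(2R)-2-(triethylsilyloxy)but-3-en-2-yl]oxolan-2-yl]nona-3,5-dien-3-yl trifluoromethanesulfonate
Product: 23 (1R,2S,5E,7E,11R,12S)-2-[(tert-butyldimethylsilyl)oxy]-1,5,11-trimethyl-8-(propan-2-yl)-11-(triethylsilyloxy)-15-oxabicyclo[10.2.1]pentadeca-5,7-diene, via alkylborane 22 (not isolated)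
Conditions: 9-BBN, THF, 0 °C to rt; then slow addition to PdCl2(dppf) (cat.), AsPh3, Cs2CO3, DMF/THF/H2O, 50 °C, about 1 mM
Reagents that add atoms: none
Why: 9-BBN should add anti-Markovnikov to the only monosubstituted alkene (C8=C9), leaving the trisubstituted C4=C5 and the triflate-bearing C6=C7 bonds untouched for steric reasons, to give primary alkylborane 22; zerovalent palladium formed from the divalent precatalyst PdCl2(dppf) then inserts into the C7–OTf bond with retention, base-assisted transmetalation transfers the C8 alkyl group to palladium and reductive elimination forms C7–C8. The closest known reaction type is the intramolecular B-alkyl Suzuki–Miyaura macrocyclisation of alkyl-9-BBN reagents with alkenyl triflates. The 14-membered carbocycle (C1–C14) is closed end to end by this sp3–sp2 bond under high dilution, the existing 2,5-cis-tetrahydrofuran becoming the oxygen bridge of the 15-oxabicyclo[10.2.1] skeleton. No stereocentre is formed; the controlled element is olefin geometry, C8 taking the place of the triflate oxygen cis to C5, so that the ring-cis C6=C7 bond (E by the sequence rule once carbon replaces oxygen) is carried over from the chelation-derived enol triflate. The step needs ring closure to outrun oligomerisation, protodeboronation and β-hydride elimination, which dilution with slow addition, the cis arrangement of both chains on the tetrahydrofuran, the wide bite angle of dppf and AsPh3 as co-ligand are expected to secure.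

Step 17
Reactants: 23 (1R,2S,5E,7E,11R,12S)-2-[(tert-butyldimethylsilyl)oxy]-1,5,11-trimethyl-8-(propan-2-yl)-11-(triethylsilyloxy)-15-oxabicyclo[10.2.1]pentadeca-5,7-diene
Product: 24 (1R,2S,5E,7E,11R,12S)-1,5,11-trimethyl-8-(propan-2-yl)-15-oxabicyclo[10.2.1]pentadeca-5,7-diene-2,11-diol
Conditions: Bu4NF, THF, rt to 45 °C
Reagents that add atoms: none
Why: fluoride-induced desilylation should remove both the tertiary triethylsilyl and the secondary tert-butyldimethylsilyl ether without affecting the diene.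

Step 18
Reactants: 24 (1R,2S,5E,7E,11R,12S)-1,5,11-trimethyl-8-(propan-2-yl)-15-oxabicyclo[10.2.1]pentadeca-5,7-diene-2,11-diol
Product: 25 (1R,2S,5E,7E,11R,12S)-11-hydroxy-1,5,11-trimethyl-8-(propan-2-yl)-15-oxabicyclo[10.2.1]pentadeca-5,7-dien-2-yl acetate (CNP0199953.1)
Conditions: Ac2O, DMAP (cat.), Et3N, CH2Cl2, rt
Reagents that add atoms: acetic anhydride, CC(=O)OC(C)=O
Why: DMAP-catalysed acylation should acetylate the secondary C1 hydroxyl selectively, the tertiary C10 hydroxyl being unreactive under these conditions.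

## Compound list

1 | methyl 4-methyl-3-oxopentanoate | COC(=O)CC(=O)C(C)C | starting material
2 | methyl (2Z)-4-methyl-3-(trifluoromethanesulfonyloxy)pent-2-enoate | COC(=O)/C=C(\OS(=O)(=O)C(F)(F)F)C(C)C | intermediate
3 | (2Z)-1-hydroxy-4-methylpent-2-en-3-yl trifluoromethanesulfonate | OC/C=C(\OS(=O)(=O)C(F)(F)F)C(C)C | intermediate
4 | ethyl 2-(triphenylphosphoranylidene)propanoate | CCOC(=O)C(C)=P(c1ccccc1)(c1ccccc1)c1ccccc1 | starting material
5 | (2Z)-4-methyl-1-oxopent-2-en-3-yl trifluoromethanesulfonate (enal, not isolated) | O=C/C=C(\OS(=O)(=O)C(F)(F)F)C(C)C | intermediate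
6 | ethyl (2E,4Z)-2,6-dimethyl-5-(trifluoromethanesulfonyloxy)hepta-2,4-dienoate | CCOC(=O)/C(C)=C/C=C(\OS(=O)(=O)C(F)(F)F)C(C)C | intermediate
7 | (3Z,5E)-7-hydroxy-2,6-dimethylhepta-3,5-dien-3-yl trifluoromethanesulfonate | OC/C(C)=C/C=C(\OS(=O)(=O)C(F)(F)F)C(C)C | intermediate
8 | (3Z,5E)-7-bromo-2,6-dimethylhepta-3,5-dien-3-yl trifluoromethanesulfonate | BrC/C(C)=C/C=C(\OS(=O)(=O)C(F)(F)F)C(C)C | intermediate
9 | (R)-(−)-linalool, (3R)-3,7-dimethylocta-1,6-dien-3-ol | CC(C)=CCC[C@@](C)(O)C=C | starting material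
10 | (2E,6R)-2,6-dimethylocta-2,7-diene-1,6-diol | OC/C(C)=C/CC[C@@](C)(O)C=C | intermediate
11 | [(2R,3R)-3-[(3R)-3-hydroxy-3-methylpent-4-en-1-yl]-2-methyloxiran-2-yl]methanol (epoxy diol, not isolated) | OC[C@@]1(C)O[C@@H]1CC[C@@](C)(O)C=C | intermediate
12 | (2R)-2-[(2S,5R)-5-ethenyl-5-methyloxolan-2-yl]propane-1,2-diol | OC[C@@](C)(O)[C@@H]1CC[C@@](C)(O1)C=C | intermediate
13 | bis(triethylsilyl) ether of 12 | CC[Si](CC)(CC)OC[C@@](C)(O[Si](CC)(CC)CC)[C@@H]1CC[C@@](C)(O1)C=C | intermediate
14 | 1-[(2R,5S)-5-[(2R)-1,2-bis(triethylsilyloxy)propan-2-yl]-2-methyloxolan-2-yl]ethan-1-ol (both carbinol epimers) | CC[Si](CC)(CC)OC[C@@](C)(O[Si](CC)(CC)CC)[C@@H]1CC[C@@](C)(O1)C(C)O | intermediate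
15 | 1-[(2R,5S)-5-[(2R)-1,2-bis(triethylsilyloxy)propan-2-yl]-2-methyloxolan-2-yl]ethan-1-one | CC[Si](CC)(CC)OC[C@@](C)(O[Si](CC)(CC)CC)[C@@H]1CC[C@@](C)(O1)C(C)=O | intermediate
16 | (2S)-2-[(2S,5R)-5-acetyl-5-methyloxolan-2-yl]-2-(triethylsilyloxy)propanal | O=C[C@@](C)(O[Si](CC)(CC)CC)[C@@H]1CC[C@@](C)(O1)C(C)=O | intermediate
17 | 1-[(2R,5S)-2-methyl-5-[(2R)-2-(triethylsilyloxy)but-3-en-2-yl]oxolan-2-yl]ethan-1-one | C=C[C@@](C)(O[Si](CC)(CC)CC)[C@@H]1CC[C@@](C)(O1)C(C)=O | intermediate
18 | lithium enolate of 17 (lithium 1-substituted ethen-1-olate, not isolated) | C=C[C@@](C)(O[Si](CC)(CC)CC)[C@@H]1CC[C@@](C)(O1)C(=C)[O-].[Li+] | intermediate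
19 | (3Z,5E)-2,6-dimethyl-9-[(2R,5S)-2-methyl-5-[(2R)-2-(triethylsilyloxy)but-3-en-2-yl]oxolan-2-yl]-9-oxonona-3,5-dien-3-yl trifluoromethanesulfonate | C=C[C@@](C)(O[Si](CC)(CC)CC)[C@@H]1CC[C@@](C)(O1)C(=O)CC/C(C)=C/C=C(\OS(=O)(=O)C(F)(F)F)C(C)C | intermediate
20 | (3Z,5E,9S)-9-hydroxy analogue of 19 (C1 carbinol, 1S) | C=C[C@@](C)(O[Si](CC)(CC)CC)[C@@H]1CC[C@@](C)(O1)[C@@H](O)CC/C(C)=C/C=C(\OS(=O)(=O)C(F)(F)F)C(C)C | intermediate
21 | seco dienyl triflate: (3Z,5E,9S)-9-[(tert-butyldimethylsilyl)oxy]-2,6-dimethyl-9-[(2R,5S)-2-methyl-5-[(2R)-2-(triethylsilyloxy)but-3-en-2-yl]oxolan-2-yl]nona-3,5-dien-3-yl trifluoromethanesulfonate | C=C[C@@](C)(O[Si](CC)(CC)CC)[C@@H]1CC[C@@](C)(O1)[C@@H](O[Si](C)(C)C(C)(C)C)CC/C(C)=C/C=C(\OS(=O)(=O)C(F)(F)F)C(C)C | intermediate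
22 | C8 B-alkyl-9-borabicyclo[3.3.1]nonane adduct of 21 (not isolated) | C1CCC2CCCC1B2CC[C@@](C)(O[Si](CC)(CC)CC)[C@@H]1CC[C@@](C)(O1)[C@@H](O[Si](C)(C)C(C)(C)C)CC/C(C)=C/C=C(\OS(=O)(=O)C(F)(F)F)C(C)C | intermediate
23 | (1R,2S,5E,7E,11R,12S)-2-[(tert-butyldimethylsilyl)oxy]-1,5,11-trimethyl-8-(propan-2-yl)-11-(triethylsilyloxy)-15-oxabicyclo[10.2.1]pentadeca-5,7-diene | CC(C)(C)[Si](C)(C)O[C@H]1CC/C(C)=C/C=C(/C(C)C)CC[C@@](C)(O[Si](CC)(CC)CC)[C@@H]2CC[C@@]1(C)O2 | intermediate
24 | (1R,2S,5E,7E,11R,12S)-1,5,11-trimethyl-8-(propan-2-yl)-15-oxabicyclo[10.2.1]pentadeca-5,7-diene-2,11-diol | O[C@H]1CC/C(C)=C/C=C(/C(C)C)CC[C@@](C)(O)[C@@H]2CC[C@@]1(C)O2 | intermediate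
25 | (1R,2S,5E,7E,11R,12S)-11-hydroxy-1,5,11-trimethyl-8-(propan-2-yl)-15-oxabicyclo[10.2.1]pentadeca-5,7-dien-2-yl acetate | CC(=O)O[C@H]1CC/C(C)=C/C=C(/C(C)C)CC[C@@](C)(O)[C@@H]2CC[C@@]1(C)O2 | target

## Step count and risks

Total step count: 18. Longest linear sequence: 13 (steps 6–18, from (R)-linalool).

Steps most likely to fail:

1. Step 16 (macrocyclisation). Intermolecular coupling to oligomers, protodeboronation of the alkylborane or β-hydride elimination from the alkylpalladium species may outrun ring closure. The fallback sets out from 21 and returns at 23, keeping the C7–C8 bond but changing the organometallic. Hydroboration of 21 as before and oxidation of the borane with NaBO3·4H2O should give the primary C8 alcohol F1. Iodination (I2, PPh3, imidazole) should give the primary C8 iodide F2. Zinc insertion (Zn dust, LiCl, THF) should give the alkylzinc iodide F3, which is added slowly to PdCl2(dppf) in THF/NMP for an intramolecular Negishi coupling to 23; this needs no aqueous base and the reagent cannot protodeboronate.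

2. Step 13 (fragment union). Proton exchange between the product ketone and unreacted enolate may lead to double alkylation, and the dienyl bromide may ionise or be attacked at the diene terminus. The fallback sets out from 17 and returns at 19, using an aza-enolate. Condensation of 17 with 1,1-dimethylhydrazine should give the N,N-dimethylhydrazone F4. Metalation with LiN(iPr)2 and alkylation with 8 should give the C2-alkylated hydrazone F5, and hydrolysis with Cu(OAc)2 in aqueous THF should release ketone 19.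

3. Step 14 (C1 reduction). The α-oxygenated quaternary centre may oppose the catalyst and erode facial selectivity, or hydride transfer to the hindered ketone may be slow. The fallback sets out from 19 and returns at 20, replacing reagent control by substrate control with recycling. Chelation-controlled reduction with Zn(BH4)2 (Et2O, −20 °C), in which zinc bridges the ring oxygen and the carbonyl oxygen, is followed by chromatographic separation of 20 from the (9R) carbinol epimer F6. F6 is returned to 19 with Dess–Martin periodinane and resubmitted.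

## Further compounds

F1 | step 16 | C8 primary alcohol from hydroboration–oxidation of 21 | OCC[C@@](C)(O[Si](CC)(CC)CC)[C@@H]1CC[C@@](C)(O1)[C@@H](O[Si](C)(C)C(C)(C)C)CC/C(C)=C/C=C(\OS(=O)(=O)C(F)(F)F)C(C)C
F2 | step 16 | C8 primary iodide | ICC[C@@](C)(O[Si](CC)(CC)CC)[C@@H]1CC[C@@](C)(O1)[C@@H](O[Si](C)(C)C(C)(C)C)CC/C(C)=C/C=C(\OS(=O)(=O)C(F)(F)F)C(C)C
F3 | step 16 | C8 alkylzinc iodide | I[Zn]CC[C@@](C)(O[Si](CC)(CC)CC)[C@@H]1CC[C@@](C)(O1)[C@@H](O[Si](C)(C)C(C)(C)C)CC/C(C)=C/C=C(\OS(=O)(=O)C(F)(F)F)C(C)C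
F4 | step 13 | N,N-dimethylhydrazone of 17 | C=C[C@@](C)(O[Si](CC)(CC)CC)[C@@H]1CC[C@@](C)(O1)C(C)=NN(C)C
F5 | step 13 | C2-alkylated N,N-dimethylhydrazone (hydrazone of 19) | C=C[C@@](C)(O[Si](CC)(CC)CC)[C@@H]1CC[C@@](C)(O1)C(=NN(C)C)CC/C(C)=C/C=C(\OS(=O)(=O)C(F)(F)F)C(C)C
F6 | step 14 | (9R) carbinol epimer of 20 | C=C[C@@](C)(O[Si](CC)(CC)CC)[C@@H]1CC[C@@](C)(O1)[C@H](O)CC/C(C)=C/C=C(\OS(=O)(=O)C(F)(F)F)C(C)C
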